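**Strategy.** Germacranolide numbering is used (ring C1–C10; lactone C11 α-carbon, C12 carbonyl, C13 methylene). Everything rests on the C7–C11 bond of the γ-lactone ring (O, C12, C11, C7, C6). The all-cis C6–O/C7–C11/C8–O triad is read as a trans C7–C8 epoxide whose C6 oxygen carries a phosphonoacetate: its carbanion (C11) opens the epoxide at C7 by 5-exo-tet attack with inversion, setting C7, releasing the C8 hydroxyl for the tiglate, and giving an α-phosphono lactone that is methylenated with formaldehyde in the same flask. The precursor is an open-chain Sharpless epoxy alcohol acylated with inversion; Nozaki–Hiyama–Kishi closure (C2–C3) builds the ten-membered ring later.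

Key step: step 14

Remark: the target is taken to persist as the open C5-hydroxy C2-ketone drawn, not as a transannular C2/C5 hemiketal; methyl groups sit on C4 and C10.

Step 1
Reactants: 1 (R)-2,2-dimethyl-1,3-dioxolane-4-carbaldehyde
Product: 2 (S)-4-ethynyl-2,2-dimethyl-1,3-dioxolane
Conditions: dimethyl (1-diazo-2-oxopropyl)phosphonate, K2CO3, MeOH, 0 °C → rt
Reagents that add atoms: dimethyl (1-diazo-2-oxopropyl)phosphonate CC(=O)C(=[N+]=[N-])P(=O)(OC)OC
Why: Seyferth–Gilbert homologation in its Ohira–Bestmann form converts the aldehyde into the terminal alkyne (future C3 and C4) under carbonate conditions mild enough to leave the dioxolane stereocentre (future C5) untouched, the descriptor changing from R to S only through the priority rules.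

Step 2
Reactants: 2 (S)-4-ethynyl-2,2-dimethyl-1,3-dioxolane
Product: 3 (S)-but-3-yne-1,2-diol
Conditions: Dowex 50W (H+ form), THF/H2O, rt
Reagents that add atoms: none
Why: Acid-catalysed acetal hydrolysis frees the propargylic hydroxyl that must direct the next step and does not touch the stereocentre.

Step 3
Reactants: 3 (S)-but-3-yne-1,2-diol
Product: 5 (2S,3Z)-4-iodo-3-methylbut-3-ene-1,2-diol, via alkenylmagnesium bis-alkoxide 4 (not isolated)
Conditions: MeMgBr (excess), CuI (cat.), THF, −10 °C → rt; then I2, −40 → 0 °C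
Reagents that add atoms: methylmagnesium bromide C[Mg]Br; iodine II
Why: Copper-catalysed anti-carbomagnesiation of the propargylic magnesium alkoxide delivers methyl to C4 and magnesium to C3 within a five-membered chelate, and iodinolysis with retention gives the Z iodoalkene in which iodine is cis to C5, the geometry later needed for the Z enone.

Step 4
Reactants: 5 (2S,3Z)-4-iodo-3-methylbut-3-ene-1,2-diol
Product: 6 (4S)-4-[(1Z)-1-iodoprop-1-en-2-yl]-2-(4-methoxyphenyl)-1,3-dioxolane (both acetal epimers)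
Conditions: 4-MeOC6H4CH(OMe)2, PPTS (cat.), CH2Cl2, rt
Reagents that add atoms: 4-methoxybenzaldehyde dimethyl acetal COC(OC)c1ccc(OC)cc1
Why: Acid-catalysed transacetalisation ties both hydroxyls into a 4-methoxybenzylidene acetal, whose new acetal centre is inconsequential because it is destroyed in step 5.

Step 5
Reactants: 6 (4S)-4-[(1Z)-1-iodoprop-1-en-2-yl]-2-(4-methoxyphenyl)-1,3-dioxolane
Product: 7 (2S,3Z)-4-iodo-2-[(4-methoxybenzyl)oxy]-3-methylbut-3-en-1-ol
Conditions: i-Bu2AlH, CH2Cl2, −78 → 0 °C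
Reagents that add atoms: none
Why: Regioselective reductive acetal opening, in which aluminium coordinates the less hindered primary oxygen, that C–O bond ionises and hydride reduces the oxocarbenium ion, leaves the PMB ether on the secondary C5 oxygen and the primary C6 hydroxyl free.

Step 6
Reactants: 7 (2S,3Z)-4-iodo-2-[(4-methoxybenzyl)oxy]-3-methylbut-3-en-1-ol
Product: 8 (2S,3Z)-4-iodo-2-[(4-methoxybenzyl)oxy]-3-methylbut-3-enal
Conditions: Dess–Martin periodinane, NaHCO3, CH2Cl2, 0 °C; used at once without chromatography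
Reagents that add atoms: none
Why: Buffered Dess–Martin oxidation gives the α-alkoxy aldehyde under non-basic conditions that should avoid epimerisation at C5 and migration of the β,γ-double bond.

Step 7
Reactants: 9 3-methylbut-2-en-1-ol (prenol)
Product: 10 tert-butyldimethyl[(3-methylbut-2-en-1-yl)oxy]silane
Conditions: TBSCl, imidazole, CH2Cl2, rt
Reagents that add atoms: tert-butyldimethylsilyl chloride CC(C)(C)[Si](C)(C)Cl
Why: Standard silylation protects the future C2 hydroxyl.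

Step 8
Reactants: 10 tert-butyldimethyl[(3-methylbut-2-en-1-yl)oxy]silane
Product: 11 (2E)-4-[(tert-butyldimethylsilyl)oxy]-2-methylbut-2-en-1-ol
Conditions: SeO2 (cat.), t-BuOOH, salicylic acid (cat.), CH2Cl2, rt
Reagents that add atoms: tert-butyl hydroperoxide CC(C)(C)OO
Why: Riley allylic oxidation (ene reaction followed by [2,3]-sigmatropic shift) hydroxylates selectively the (E)-methyl group of the trisubstituted alkene and so fixes the E geometry of the future C10=C1 bond.

Step 9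
Reactants: 11 (2E)-4-[(tert-butyldimethylsilyl)oxy]-2-methylbut-2-en-1-ol
Product: 12 {[(2E)-4-bromo-3-methylbut-2-en-1-yl]oxy}(tert-butyl)dimethylsilane
Conditions: CBr4, PPh3, CH2Cl2, 0 °C
Reagents that add atoms: carbon tetrabromide BrC(Br)(Br)Br
Why: Appel bromination converts the primary allylic alcohol into the bromide under neutral conditions that keep the silyl ether and the olefin geometry.

Step 10
Reactants: 12 {[(2E)-4-bromo-3-methylbut-2-en-1-yl]oxy}(tert-butyl)dimethylsilane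
Product: 13 tert-butyldimethyl{[(2E)-3-methylhex-2-en-5-yn-1-yl]oxy}silane
Conditions: HC≡CMgBr (excess), CuCl (cat.), THF, 0 °C → rt
Reagents that add atoms: ethynylmagnesium bromide C#C[Mg]Br
Why: Copper-catalysed coupling of an alkynyl Grignard reagent with a primary allylic bromide proceeds at the unhindered CH2 terminus (SN2) to give the skipped enyne that carries C7 and C8.

Step 11
Reactants: 13 tert-butyldimethyl{[(2E)-3-methylhex-2-en-5-yn-1-yl]oxy}silane; 8 (2S,3Z)-4-iodo-2-[(4-methoxybenzyl)oxy]-3-methylbut-3-enal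
Product: 16 (1Z,3S,4S,5E,8E)-10-[(tert-butyldimethylsilyl)oxy]-1-iodo-3-[(4-methoxybenzyl)oxy]-2,8-dimethyldeca-1,5,8-trien-4-ol, via alkenylzirconocene chloride 14 (not isolated), via alkenyl(methyl)zinc 15 (not isolated)
Conditions: Cp2Zr(H)Cl, CH2Cl2, rt; Me2Zn, −65 °C; then 8, −65 → 0 °C
Reagents that add atoms: none
Why: Schwartz hydrozirconation adds Zr–H syn to the terminal alkyne, zirconium-to-zinc transmetalation gives an (E)-alkenylzinc, and its 1,2-addition through the Cram chelate (zinc bridging the aldehyde oxygen and the C5 OPMB oxygen) sets the C6 carbinol syn to C5, any anti epimer being mismatched in step 12.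

Step 12
Reactants: 16 (1Z,3S,4S,5E,8E)-10-[(tert-butyldimethylsilyl)oxy]-1-iodo-3-[(4-methoxybenzyl)oxy]-2,8-dimethyldeca-1,5,8-trien-4-ol
Product: 17 (1Z,3S,4R,5R,6R,8E)-10-[(tert-butyldimethylsilyl)oxy]-5,6-epoxy-1-iodo-3-[(4-methoxybenzyl)oxy]-2,8-dimethyldeca-1,8-dien-4-ol
Conditions: Ti(OiPr)4 (cat.), D-(−)-diisopropyl tartrate, t-BuOOH, 4 Å MS, CH2Cl2, −20 °C
Reagents that add atoms: tert-butyl hydroperoxide CC(C)(C)OO
Why: Sharpless asymmetric epoxidation of the secondary (E)-allylic alcohol in the matched sense delivers oxygen to the C7=C8 face that gives the erythro epoxy alcohol, while the silylated allylic ether and the iodoalkene are inert.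

Step 13
Reactants: 17 (1Z,3S,4R,5R,6R,8E)-10-[(tert-butyldimethylsilyl)oxy]-5,6-epoxy-1-iodo-3-[(4-methoxybenzyl)oxy]-2,8-dimethyldeca-1,8-dien-4-ol; 18 2-(diethoxyphosphoryl)acetic acid
Product: 19 (1Z,3S,4S,5S,6R,8E)-10-[(tert-butyldimethylsilyl)oxy]-5,6-epoxy-1-iodo-3-[(4-methoxybenzyl)oxy]-2,8-dimethyldeca-1,8-dien-4-yl 2-(diethoxyphosphoryl)acetate
Conditions: PPh3, DIAD, toluene, 0 °C → rt
Reagents that add atoms: none
Why: Mitsunobu esterification displaces the activated C6 oxygen by the carboxylate with inversion, which at once places the C11–C12 unit on O6 and turns the erythro epoxy alcohol into the threo ester whose C6–O bond is syn to the epoxide C7–O bond.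

Step 14
Reactants: 19 (1Z,3S,4S,5S,6R,8E)-10-[(tert-butyldimethylsilyl)oxy]-5,6-epoxy-1-iodo-3-[(4-methoxybenzyl)oxy]-2,8-dimethyldeca-1,8-dien-4-yl 2-(diethoxyphosphoryl)acetate
Product: 21 (4R,5R)-4-[(1R,3E)-5-[(tert-butyldimethylsilyl)oxy]-1-hydroxy-3-methylpent-3-en-1-yl]-5-[(1S,2Z)-3-iodo-1-[(4-methoxybenzyl)oxy]-2-methylprop-2-en-1-yl]-3-methylideneoxolan-2-one, via α-phosphono lactone 20 (not isolated)
Conditions: NaH, THF, 0 → 45 °C; then (CH2O)n, 0 °C → rt
Reagents that add atoms: formaldehyde (as paraformaldehyde) C=O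
Why: NaH deprotonates the phosphonoacetate and the C11 carbanion opens the trans C7–C8 epoxide at C7 by SN2 attack anti to the epoxide oxygen; proton transfer from the acidic α-phosphono C–H to the C8 alkoxide then gives the phosphonate carbanion of 20, which undergoes Horner–Wadsworth–Emmons olefination with formaldehyde to install C13. The closest known type is the intramolecular alkylation of a stabilised carbanion by an epoxide, the opening stage of the Wadsworth–Emmons cyclopropanation, followed by the standard formaldehyde methylenation of α-phosphono lactones. The lactone ring (O, C12, C11, C7, C6) closes in the 5-exo-tet mode. C7 is set by stereospecific inversion at the epoxide carbon, so the Sharpless epoxide of step 12 and the inverted C6 centre of step 13 together dictate the all-cis relation of C6–O, C7–C11 and C8–O; C8 keeps its oxygen with retention and the transient C11 centre is erased by the olefination. The step needs attack at C7 (5-exo) and not at C8 (6-endo), which the shorter tether and the electronically unbiased, alkyl-flanked C8 should secure. It also needs the opening and olefination to outrun phosphoryl transfer to the C8 alkoxide (cyclopropane formation) and translactonisation to O8, which the moderate temperature, the fast internal proton transfer and the immediate formaldehyde quench should secure.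

Step 15
Reactants: 21 (4R,5R)-4-[(1R,3E)-5-[(tert-butyldimethylsilyl)oxy]-1-hydroxy-3-methylpent-3-en-1-yl]-5-[(1S,2Z)-3-iodo-1-[(4-methoxybenzyl)oxy]-2-methylprop-2-en-1-yl]-3-methylideneoxolan-2-one; 22 (2E)-2-methylbut-2-enoyl chloride (tigloyl chloride)
Product: 23 (1R,3E)-5-[(tert-butyldimethylsilyl)oxy]-1-[(2R,3R)-2-{(1S,2Z)-3-iodo-1-[(4-methoxybenzyl)oxy]-2-methylprop-2-en-1-yl}-4-methylidene-5-oxooxolan-3-yl]-3-methylpent-3-en-1-yl (2E)-2-methylbut-2-enoate
Conditions: pyridine, DMAP (cat.), CH2Cl2, 0 °C → rt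
Reagents that add atoms: none
Why: DMAP-catalysed acylation of the free C8 hydroxyl installs the tiglate directly, so that C8 never needs a protecting group.

Step 16
Reactants: 23 the C2 silyl ether tiglate named in step 15
Product: 24 (1R,3E)-5-hydroxy-1-[(2R,3R)-2-{(1S,2Z)-3-iodo-1-[(4-methoxybenzyl)oxy]-2-methylprop-2-en-1-yl}-4-methylidene-5-oxooxolan-3-yl]-3-methylpent-3-en-1-yl (2E)-2-methylbut-2-enoate
Conditions: HF·pyridine, pyridine, THF, 0 °C → rt
Reagents that add atoms: none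
Why: Buffered fluoride desilylation cleaves the primary allylic silyl ether, while the PMB ether, both esters and the iodoalkene are stable to it.

Step 17
Reactants: 24 the C2 allylic alcohol named in step 16
Product: 25 (1R)-2-[(2R,3R)-3-(hydroxymethyl)-2-methyloxiran-2-yl]-1-[(2R,3R)-2-{(1S,2Z)-3-iodo-1-[(4-methoxybenzyl)oxy]-2-methylprop-2-en-1-yl}-4-methylidene-5-oxooxolan-3-yl]ethyl (2E)-2-methylbut-2-enoate
Conditions: Ti(OiPr)4 (cat.), D-(−)-diethyl tartrate, t-BuOOH, 4 Å MS, CH2Cl2, −20 °C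
Reagents that add atoms: tert-butyl hydroperoxide CC(C)(C)OO
Why: Sharpless asymmetric epoxidation under reagent control delivers oxygen to the face of the (E)-trisubstituted allylic alcohol that sets C10 and C1 as in the target (the sense opposite to that of geraniol with the L-tartrate), and the electron-poor methylene lactone, tiglate and iodoalkene do not react.

Step 18
Reactants: 25 the C1/C10 epoxy alcohol named in step 17
Product: 26 (1R)-2-[(2R,3S)-3-formyl-2-methyloxiran-2-yl]-1-[(2R,3R)-2-{(1S,2Z)-3-iodo-1-[(4-methoxybenzyl)oxy]-2-methylprop-2-en-1-yl}-4-methylidene-5-oxooxolan-3-yl]ethyl (2E)-2-methylbut-2-enoate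
Conditions: Dess–Martin periodinane, NaHCO3, CH2Cl2, 0 °C → rt
Reagents that add atoms: none
Why: Dess–Martin oxidation gives the α,β-epoxy aldehyde without opening the epoxide or epimerising C1.

Step 19
Reactants: 26 the epoxy aldehyde alkenyl iodide named in step 18
Product: 27 (1R,5S,6R,7R,8R,10R)-1,10-epoxy-2-hydroxy-5-[(4-methoxybenzyl)oxy]-8-[(2E)-2-methylbut-2-enoyloxy]germacra-3Z,11(13)-dien-12,6-olide (both C2 epimers)
Conditions: CrCl2 (excess), NiCl2 (cat.), DMSO/THF, rt, high dilution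
Reagents that add atoms: none
Why: In the Nozaki–Hiyama–Kishi reaction nickel activates the alkenyl iodide, transmetalation gives an alkenylchromium species that adds chemoselectively to the aldehyde with retention of the Z geometry and closes the ten-membered ring at C2–C3, the uncontrolled C2 carbinol centre being erased in step 20.

Step 20
Reactants: 27 the macrocyclic C2 alcohol named in step 19
Product: 28 (1S,5S,6R,7R,8R,10R)-1,10-epoxy-5-[(4-methoxybenzyl)oxy]-8-[(2E)-2-methylbut-2-enoyloxy]-2-oxogermacra-3Z,11(13)-dien-12,6-olide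
Conditions: Dess–Martin periodinane, NaHCO3, CH2Cl2, rt
Reagents that add atoms: none
Why: Dess–Martin oxidation of both C2 epimers converges on the Z enone flanked by the epoxide.

Step 21
Reactants: 28 the PMB-protected enone named in step 20
Product: 29 (1S,5S,6R,7R,8R,10R)-1,10-epoxy-5-hydroxy-8-[(2E)-2-methylbut-2-enoyloxy]-2-oxogermacra-3Z,11(13)-dien-12,6-olide (CNP0345622.1)
Conditions: DDQ, CH2Cl2/pH 7 buffer, 0 °C → rt
Reagents that add atoms: none
Why: Oxidative PMB cleavage by DDQ (hydride abstraction to the oxocarbenium ion, then hydrolysis) frees the C5 hydroxyl under neutral conditions tolerated by the epoxy ketone, the methylene lactone and the tiglate.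

**Compound list**

1 | (R)-2,2-dimethyl-1,3-dioxolane-4-carbaldehyde | CC1(C)OC[C@H](C=O)O1 | starting material
2 | (S)-4-ethynyl-2,2-dimethyl-1,3-dioxolane | CC1(C)OC[C@H](C#C)O1 | intermediate
3 | (S)-but-3-yne-1,2-diol | OC[C@@H](O)C#C | intermediate
4 | (Z)-alkenylmagnesium bromide bis(bromomagnesium alkoxide) from carbomagnesiation of 3 | Br[Mg]/C=C(/C)[C@H](O[Mg]Br)CO[Mg]Br | intermediate (not isolated)
5 | (2S,3Z)-4-iodo-3-methylbut-3-ene-1,2-diol | OC[C@@H](O)/C(C)=C\I | intermediate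
6 | (4S)-4-[(1Z)-1-iodoprop-1-en-2-yl]-2-(4-methoxyphenyl)-1,3-dioxolane | COc1ccc(C2OC[C@H](/C(C)=C\I)O2)cc1 | intermediate
7 | (2S,3Z)-4-iodo-2-[(4-methoxybenzyl)oxy]-3-methylbut-3-en-1-ol | OC[C@@H](OCc1ccc(OC)cc1)/C(C)=C\I | intermediate
8 | (2S,3Z)-4-iodo-2-[(4-methoxybenzyl)oxy]-3-methylbut-3-enal | O=C[C@@H](OCc1ccc(OC)cc1)/C(C)=C\I | intermediate
9 | 3-methylbut-2-en-1-ol | CC(C)=CCO | starting material
10 | tert-butyldimethyl[(3-methylbut-2-en-1-yl)oxy]silane | CC(C)=CCO[Si](C)(C)C(C)(C)C | intermediate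
11 | (2E)-4-[(tert-butyldimethylsilyl)oxy]-2-methylbut-2-en-1-ol | OC/C(C)=C/CO[Si](C)(C)C(C)(C)C | intermediate
12 | {[(2E)-4-bromo-3-methylbut-2-en-1-yl]oxy}(tert-butyl)dimethylsilane | BrC/C(C)=C/CO[Si](C)(C)C(C)(C)C | intermediate
13 | tert-butyldimethyl{[(2E)-3-methylhex-2-en-5-yn-1-yl]oxy}silane | C#CC/C(C)=C/CO[Si](C)(C)C(C)(C)C | intermediate
14 | chloro[(1E,4E)-6-[(tert-butyldimethylsilyl)oxy]-4-methylhexa-1,4-dien-1-yl]zirconocene | Cl[Zr](/C=C/C/C(C)=C/CO[Si](C)(C)C(C)(C)C)(C1C=CC=C1)C1C=CC=C1 | intermediate (not isolated)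
15 | [(1E,4E)-6-[(tert-butyldimethylsilyl)oxy]-4-methylhexa-1,4-dien-1-yl](methyl)zinc | C[Zn]/C=C/C/C(C)=C/CO[Si](C)(C)C(C)(C)C | intermediate (not isolated)
16 | (1Z,3S,4S,5E,8E)-10-[(tert-butyldimethylsilyl)oxy]-1-iodo-3-[(4-methoxybenzyl)oxy]-2,8-dimethyldeca-1,5,8-trien-4-ol | O[C@H]([C@@H](OCc1ccc(OC)cc1)/C(C)=C\I)/C=C/C/C(C)=C/CO[Si](C)(C)C(C)(C)C | intermediate
17 | (1Z,3S,4R,5R,6R,8E)-10-[(tert-butyldimethylsilyl)oxy]-5,6-epoxy-1-iodo-3-[(4-methoxybenzyl)oxy]-2,8-dimethyldeca-1,8-dien-4-ol | O[C@H]([C@@H](OCc1ccc(OC)cc1)/C(C)=C\I)[C@H]1O[C@@H]1C/C(C)=C/CO[Si](C)(C)C(C)(C)C | intermediate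
18 | 2-(diethoxyphosphoryl)acetic acid | OC(=O)CP(=O)(OCC)OCC | starting material
19 | (1Z,3S,4S,5S,6R,8E)-10-[(tert-butyldimethylsilyl)oxy]-5,6-epoxy-1-iodo-3-[(4-methoxybenzyl)oxy]-2,8-dimethyldeca-1,8-dien-4-yl 2-(diethoxyphosphoryl)acetate | CCOP(=O)(OCC)CC(=O)O[C@@H]([C@@H](OCc1ccc(OC)cc1)/C(C)=C\I)[C@H]1O[C@@H]1C/C(C)=C/CO[Si](C)(C)C(C)(C)C | intermediate
20 | diethyl [(4R,5R)-4-[(1R,3E)-5-[(tert-butyldimethylsilyl)oxy]-1-hydroxy-3-methylpent-3-en-1-yl]-5-[(1S,2Z)-3-iodo-1-[(4-methoxybenzyl)oxy]-2-methylprop-2-en-1-yl]-2-oxooxolan-3-yl]phosphonate (C3 epimers) | CCOP(=O)(OCC)C1C(=O)O[C@@H]([C@@H](OCc2ccc(OC)cc2)/C(C)=C\I)[C@H]1[C@H](O)C/C(C)=C/CO[Si](C)(C)C(C)(C)C | intermediate (not isolated)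
21 | (4R,5R)-4-[(1R,3E)-5-[(tert-butyldimethylsilyl)oxy]-1-hydroxy-3-methylpent-3-en-1-yl]-5-[(1S,2Z)-3-iodo-1-[(4-methoxybenzyl)oxy]-2-methylprop-2-en-1-yl]-3-methylideneoxolan-2-one | C=C1C(=O)O[C@@H]([C@@H](OCc2ccc(OC)cc2)/C(C)=C\I)[C@H]1[C@H](O)C/C(C)=C/CO[Si](C)(C)C(C)(C)C | intermediate
22 | (2E)-2-methylbut-2-enoyl chloride | C/C=C(\C)C(Cl)=O | starting material
23 | (1R,3E)-5-[(tert-butyldimethylsilyl)oxy]-1-[(2R,3R)-2-{(1S,2Z)-3-iodo-1-[(4-methoxybenzyl)oxy]-2-methylprop-2-en-1-yl}-4-methylidene-5-oxooxolan-3-yl]-3-methylpent-3-en-1-yl (2E)-2-methylbut-2-enoate | C=C1C(=O)O[C@@H]([C@@H](OCc2ccc(OC)cc2)/C(C)=C\I)[C@H]1[C@H](OC(=O)/C(C)=C/C)C/C(C)=C/CO[Si](C)(C)C(C)(C)C | intermediate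
24 | (1R,3E)-5-hydroxy-1-[(2R,3R)-2-{(1S,2Z)-3-iodo-1-[(4-methoxybenzyl)oxy]-2-methylprop-2-en-1-yl}-4-methylidene-5-oxooxolan-3-yl]-3-methylpent-3-en-1-yl (2E)-2-methylbut-2-enoate | C=C1C(=O)O[C@@H]([C@@H](OCc2ccc(OC)cc2)/C(C)=C\I)[C@H]1[C@H](OC(=O)/C(C)=C/C)C/C(C)=C/CO | intermediate
25 | (1R)-2-[(2R,3R)-3-(hydroxymethyl)-2-methyloxiran-2-yl]-1-[(2R,3R)-2-{(1S,2Z)-3-iodo-1-[(4-methoxybenzyl)oxy]-2-methylprop-2-en-1-yl}-4-methylidene-5-oxooxolan-3-yl]ethyl (2E)-2-methylbut-2-enoate | C=C1C(=O)O[C@@H]([C@@H](OCc2ccc(OC)cc2)/C(C)=C\I)[C@H]1[C@H](OC(=O)/C(C)=C/C)C[C@@]1(C)O[C@@H]1CO | intermediate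
26 | (1R)-2-[(2R,3S)-3-formyl-2-methyloxiran-2-yl]-1-[(2R,3R)-2-{(1S,2Z)-3-iodo-1-[(4-methoxybenzyl)oxy]-2-methylprop-2-en-1-yl}-4-methylidene-5-oxooxolan-3-yl]ethyl (2E)-2-methylbut-2-enoate | C=C1C(=O)O[C@@H]([C@@H](OCc2ccc(OC)cc2)/C(C)=C\I)[C@H]1[C@H](OC(=O)/C(C)=C/C)C[C@@]1(C)O[C@@H]1C=O | intermediate
27 | (1R,5S,6R,7R,8R,10R)-1,10-epoxy-2-hydroxy-5-[(4-methoxybenzyl)oxy]-8-[(2E)-2-methylbut-2-enoyloxy]germacra-3Z,11(13)-dien-12,6-olide (C2 epimers) | C=C1C(=O)O[C@@H]2[C@H]1[C@H](OC(=O)/C(C)=C/C)C[C@@]1(C)O[C@@H]1C(O)/C=C(/C)[C@@H]2OCc1ccc(OC)cc1 | intermediate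
28 | (1S,5S,6R,7R,8R,10R)-1,10-epoxy-5-[(4-methoxybenzyl)oxy]-8-[(2E)-2-methylbut-2-enoyloxy]-2-oxogermacra-3Z,11(13)-dien-12,6-olide | C=C1C(=O)O[C@@H]2[C@H]1[C@H](OC(=O)/C(C)=C/C)C[C@@]1(C)O[C@@H]1C(=O)/C=C(/C)[C@@H]2OCc1ccc(OC)cc1 | intermediate
29 | (1S,5S,6R,7R,8R,10R)-1,10-epoxy-5-hydroxy-8-[(2E)-2-methylbut-2-enoyloxy]-2-oxogermacra-3Z,11(13)-dien-12,6-olide (CNP0345622.1) | C=C1C(=O)O[C@@H]2[C@H]1[C@H](OC(=O)/C(C)=C/C)C[C@@]1(C)O[C@@H]1C(=O)/C=C(/C)[C@@H]2O | target

**Step count and risks**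

Total step count: 21. Longest linear sequence: 17 steps (steps 1–6, then 11–21, from compound 1).

Steps most likely to fail:

1. Step 14 (key step). The stabilised carbanion may open the epoxide too slowly, so that phosphoryl transfer to the C8 alkoxide followed by 3-exo displacement (the cyclopropanation pathway) or translactonisation to O8 competes with the intended closure and olefination. Fallback, setting out from 17 and returning at 21, by a phosphorus-free ester enolate route: Mitsunobu esterification of 17 with acetic acid (PPh3, DIAD) would give the inverted C6 acetate F1. LiHMDS in THF from −78 to 0 °C would form the ester enolate, whose 5-exo-tet opening of the epoxide at C7 would give the saturated cis-lactone alcohol F2. Double deprotonation with LDA and trapping with Eschenmoser's salt would give the Mannich base F3, methyl iodide would quaternise it to the ammonium iodide F4, and NaHCO3 would eliminate trimethylamine to give 21.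

2. Step 19. Strain in the forming ten-membered ring (trans-epoxide, cis-fused lactone) may slow the intramolecular addition, so that protonation of the alkenylchromium species or intermolecular coupling takes over. Fallback, setting out from 26 and returning at 28, by an acylative cross-coupling that forms the enone directly: Pd(PPh3)4-catalysed stannylation of 26 with hexamethylditin would give the alkenylstannane aldehyde F5. Pinnick oxidation (NaClO2, NaH2PO4, 2-methylbut-2-ene) would give the epoxy acid F6, the Ghosez reagent would convert it under neutral conditions into the acid chloride F7, and an intramolecular Stille acylation (Pd2(dba)3, tri(2-furyl)phosphine, toluene, high dilution) would close the ring to 28, making step 20 unnecessary.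

3. Step 11. The α-alkoxy β,γ-unsaturated aldehyde may epimerise at C5 before it is consumed, and incomplete chelation control would erode the facial selectivity at C6. Fallback, setting out from 7 (with 13) and returning at 16, by a ketone reduction under reagent control: oxidation of 7 with TEMPO (cat.) and PhI(OAc)2 in MeCN/H2O would give the acid F8, and EDC coupling with N,O-dimethylhydroxylamine would give the Weinreb amide F9. The lithium acetylide of 13 (n-BuLi, THF, −78 °C) would add to F9 to give the ynone F10. Noyori transfer hydrogenation with RuCl[(R,R)-TsDPEN](p-cymene) in i-PrOH, the catalyst enantiomer expected to give the (4S) carbinol, would give the propargylic alcohol F11. Trans-reduction with NaAlH2(OCH2CH2OMe)2 in THF at −20 °C would give 16.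

**Further compounds**

F1 | step 14 | (1Z,3S,4S,5S,6R,8E)-10-[(tert-butyldimethylsilyl)oxy]-5,6-epoxy-1-iodo-3-[(4-methoxybenzyl)oxy]-2,8-dimethyldeca-1,8-dien-4-yl acetate | CC(=O)O[C@@H]([C@@H](OCc1ccc(OC)cc1)/C(C)=C\I)[C@H]1O[C@@H]1C/C(C)=C/CO[Si](C)(C)C(C)(C)C
F2 | step 14 | (4R,5R)-4-[(1R,3E)-5-[(tert-butyldimethylsilyl)oxy]-1-hydroxy-3-methylpent-3-en-1-yl]-5-[(1S,2Z)-3-iodo-1-[(4-methoxybenzyl)oxy]-2-methylprop-2-en-1-yl]oxolan-2-one | C1C(=O)O[C@@H]([C@@H](OCc2ccc(OC)cc2)/C(C)=C\I)[C@H]1[C@H](O)C/C(C)=C/CO[Si](C)(C)C(C)(C)C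
F3 | step 14 | 3-[(dimethylamino)methyl] derivative of F2 (C3 epimers) | CN(C)CC1C(=O)O[C@@H]([C@@H](OCc2ccc(OC)cc2)/C(C)=C\I)[C@H]1[C@H](O)C/C(C)=C/CO[Si](C)(C)C(C)(C)C
F4 | step 14 | trimethylammonium iodide of F3 | C[N+](C)(C)CC1C(=O)O[C@@H]([C@@H](OCc2ccc(OC)cc2)/C(C)=C\I)[C@H]1[C@H](O)C/C(C)=C/CO[Si](C)(C)C(C)(C)C.[I-]
F5 | step 19 | trimethylstannyl analogue of 26 (SnMe3 in place of iodine, Z retained) | C=C1C(=O)O[C@@H]([C@@H](OCc2ccc(OC)cc2)/C(C)=C\[Sn](C)(C)C)[C@H]1[C@H](OC(=O)/C(C)=C/C)C[C@@]1(C)O[C@@H]1C=O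
F6 | step 19 | oxirane-2-carboxylic acid corresponding to F5 (CO2H in place of CHO) | C=C1C(=O)O[C@@H]([C@@H](OCc2ccc(OC)cc2)/C(C)=C\[Sn](C)(C)C)[C@H]1[C@H](OC(=O)/C(C)=C/C)C[C@@]1(C)O[C@@H]1C(=O)O
F7 | step 19 | acid chloride of F6 | C=C1C(=O)O[C@@H]([C@@H](OCc2ccc(OC)cc2)/C(C)=C\[Sn](C)(C)C)[C@H]1[C@H](OC(=O)/C(C)=C/C)C[C@@]1(C)O[C@@H]1C(Cl)=O
F8 | step 11 | (2S,3Z)-4-iodo-2-[(4-methoxybenzyl)oxy]-3-methylbut-3-enoic acid | OC(=O)[C@@H](OCc1ccc(OC)cc1)/C(C)=C\I
F9 | step 11 | (2S,3Z)-4-iodo-N-methoxy-2-[(4-methoxybenzyl)oxy]-N,3-dimethylbut-3-enamide | CON(C)C(=O)[C@@H](OCc1ccc(OC)cc1)/C(C)=C\I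
F10 | step 11 | (1Z,3S,8E)-10-[(tert-butyldimethylsilyl)oxy]-1-iodo-3-[(4-methoxybenzyl)oxy]-2,8-dimethyldeca-1,8-dien-5-yn-4-one | O=C([C@@H](OCc1ccc(OC)cc1)/C(C)=C\I)C#CC/C(C)=C/CO[Si](C)(C)C(C)(C)C
F11 | step 11 | (1Z,3S,4S,8E)-10-[(tert-butyldimethylsilyl)oxy]-1-iodo-3-[(4-methoxybenzyl)oxy]-2,8-dimethyldeca-1,8-dien-5-yn-4-ol | O[C@H]([C@@H](OCc1ccc(OC)cc1)/C(C)=C\I)C#CC/C(C)=C/CO[Si](C)(C)C(C)(C)C
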